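- We choose to reckon this flask as two steps in series, the coupling partner crossing from gas into solution and then being taken up by the catalyst, and we climb its time scales from fastest to slowest.

substrate 0.050 M; gas 2.6 mM (held); free catalyst 50 µM; time 25 h

    catalyst intermediate B → free catalyst + target (k1 = 1.80 min⁻¹)
    gas ⇌ coupling partner, rate k2*(csat - [coupling partner]) (k2 = 0.00532 min⁻¹, csat = 2.6 mM)
    coupling partner + free catalyst + target → free catalyst + over-reaction product (k3 = 283 M⁻² min⁻¹)
    substrate + free catalyst ⇌ catalyst intermediate A (K4 = 11 M⁻¹, k4 = 398 M⁻¹ min⁻¹)
    coupling partner + catalyst intermediate A → catalyst intermediate B (k5 = 352 M⁻¹ min⁻¹)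

- at the start none of coupling partner is dissolved
- run time (flask): 25 h

- teal: doubling the transfer coefficient of step 2, all else as stated
- ochre: doubling the amount of free catalyst, all else as stated
- amber: doubling the saturation concentration of gas, all else as stated

- how much target there is at 25 h, in percent of the substrate charged
- concentration of coupling partner in solution at 2.5 h, in percent of saturation
- the change that raises the amount of target at 25 h, in percent of the substrate charged most ("none" if none brings more than 2 percentage points) (teal / ochre / amber / none)
- amount of target at 25 h, in percent of the substrate charged, after amber

- On the fastest rung, step 4 relaxes at k4[substrate] + k4/K4 = 56.1 min⁻¹, faster than step 1 at k1 = 1.80 min⁻¹, so we treat binding as an equilibrium, and at the substrate charge catalyst intermediate A then holds 35.5% of the catalyst.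
- On the next rung, k1 exceeds k5·csat = 0.915 min⁻¹, where csat is the saturation concentration, so catalyst intermediate B stands below intermediate A, and we leave it out of the balance, which overstates intermediate A somewhat.
- On the middle rung, the partner is consumed with the pseudo-first-order constant κ = k5[intermediate A] = 0.00625 min⁻¹, which is 1.17 times the transfer coefficient k2, so we keep both. The solution fills with time constant τ = 1/(k2 + κ) = 1.44 h.
- Adding the two resistances gives 0.00287 min⁻¹: this is g, the product of k2 and κ divided by their sum, the series constant, which multiplied by csat gives the rate of target formation. In this reckoning, dissolved partner levels off at the fraction g/κ of saturation.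
- On the last rungs, the substrate charge would last 112 h at that rate, longer than the run, and target would be lost to over-reaction on a time of 453 h, so we hold substrate at its charge and drop step 3.
- Our reckoning gives y = 21.1% and sat = 37.9%.
- Comparing the series rates after each change, we choose amber.
- After amber we expect the substrate to fall further, so we take its mean as 0.0394 M. This lowers the series constant to 0.00266 min⁻¹ and gives yb = 38.9%.
- The forecast gives 19.2%, 39%, amber and 35.5%, on the ground that “The run is gas-limited”.
- This flask gives y = 19.2%, sat = 38.7%, best = amber and yb = 34.9%. At 25.0 h, coupling partner is made 1.01 times as fast as it is used up, each step taken net. Put to use once more, g/κ = 45.9% stands beside the reading of 49.4% of saturation at 12.5 h.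
- For the neighbour flask with 8.5 × 10⁻⁵ M of free catalyst, κ becomes 0.0106 min⁻¹ and g becomes 0.00354 min⁻¹, which gives 26.5% of target at 25 h. The computed amount in that neighbour flask is 24.5%.

The rate constants were chosen freely; the run is a simulation.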